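Everything rests on cutting ring A at C1–C6 and C2–C3. The feature exploited is its resorcylate pattern. The meta-related oxygens on C2 and C4, the ester carbon on C1 and the methyl groups on C3 and C6 map atom for atom onto a malonate plus an ethyl propenyl ketone. In one operation a Michael addition and an intramolecular Claisen condensation join the two purchased, acyclic partners, dimethyl malonate and (E)-hex-4-en-3-one, into ring A at the dihydro (cyclohexanedione) level. Dehydrogenation directly afterwards gives the resorcylate, so the depside bond is made on a phenol. Its non-chelated C4 hydroxyl is esterified with a benzyl-protected ring B acid from 5-methylpyrogallol, and hydrogenolysis finishes.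

Key step: step 1

Remark on the chemistry: the target has no stereocentre and no stereogenic double bond, so no configuration has to be set; ring A is numbered from the ester-bearing carbon (C1) towards the chelated hydroxyl (C2), and ring B likewise with primes.

Step 1
Reactants: 1 dimethyl malonate; 2 (E)-hex-4-en-3-one
Product: 5 methyl 3,6-dimethyl-2,4-dioxocyclohexane-1-carboxylate (diastereomer/enol mixture), via Michael adduct 3 (not isolated), via sodium enolate 4 (not isolated)
Conditions: NaOMe (1.1 equiv), MeOH, 0 °C → reflux; then aq. HCl, 0 °C
Reagents that add atoms: sodium methoxide NaOMe, C[O-].[Na+] (its sodium is found only in salt 4)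
Why: Methoxide deprotonates 1, and the malonate anion adds in a Michael reaction to the β-carbon of 2, which forms the C1–C6 bond and turns the terminal methyl of the enone into the C6 methyl (adduct 3). Proton exchange in MeOH then supplies the ketone enolate on the ethyl side, whose carbon attacks one of the two equivalent ester carbonyls in an intramolecular Claisen (Dieckmann-type) condensation that forms C2–C3 and expels methoxide. This single ring closure is 6-exo-trig at the ester carbonyl with the enolate double bond inside the new ring (enolendo), a favoured mode. The closest known reaction type is the tandem Michael–Claisen annulation of malonates with α,β-unsaturated ketones to dihydroresorcylates, so the step stays within known chemistry. The selectivity needed is the site of closure, and the substrate secures it: the enolate on the C5 side could only close a four-membered ring, all earlier events are reversible, and deprotonation of the acidic 1,3-dione to salt 4 by a full equivalent of base pulls the equilibria to the six-membered product (NaOMe matches the esters, so ester exchange is invisible). C1, C3 and C6 arise as stereocentres under no control, C1 and C3 being epimerisable through the enols, and none is needed because step 2 makes all three sp2 carbons.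

Step 2
Reactants: 5 methyl 3,6-dimethyl-2,4-dioxocyclohexane-1-carboxylate
Product: 8 methyl 2,4-dihydroxy-3,6-dimethylbenzoate, via 3-bromo dione 6 (not isolated), via 5-bromo dione 7 (not isolated)
Conditions: Br2 (1.0 equiv), DMF, 0 °C; then 80 °C
Reagents that add atoms: bromine, BrBr (its bromine is found only in 6 and 7)
Why: Halogenation–dehydrohalogenation aromatisation of a cyclohexane-1,3-dione, a reaction type well tried on dihydroresorcylates: Br2 attacks the enolic C3 to give 6, the HBr formed relays the reversibly bound bromine on warming to C5 (7), and loss of HBr across C5–C6 with tautomerisation of both carbonyls should give the aromatic ring, while the ester stays in place as long as the bath is kept near 80 °C.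

Step 3
Reactants: 9 5-methylbenzene-1,2,3-triol (5-methylpyrogallol)
Product: 10 1,2,3-tris(benzyloxy)-5-methylbenzene
Conditions: BnBr (3.3 equiv), K2CO3, DMF, N2, 60 °C
Reagents that add atoms: benzyl bromide, BrCc1ccccc1
Why: Threefold Williamson ether synthesis on the phenoxides, run under N2 because the pyrogallol anion is oxidised by air; benzyl is chosen because it leaves at the end under neutral conditions that the depside ester tolerates.

Step 4
Reactants: 10 1,2,3-tris(benzyloxy)-5-methylbenzene
Product: 12 2,3,4-tris(benzyloxy)-6-methylbenzaldehyde, via iminium chloride 11 (not isolated)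
Conditions: POCl3 (1.5 equiv), DMF, 0 → 70 °C; then ice–water
Reagents that add atoms: N,N-dimethylformamide, CN(C)C=O (formyl carbon; its Me2N group is found only in 11); water, O (aldehyde oxygen); phosphoryl chloride, O=P(Cl)(Cl)Cl (chloride counter-ion of 11 only)
Why: Vilsmeier–Haack formylation of a strongly activated arene: the two free ring positions of 10 are related by symmetry, each ortho to one benzyloxy group and para to another, so only one aldehyde can form after hydrolysis of 11.

Step 5
Reactants: 12 2,3,4-tris(benzyloxy)-6-methylbenzaldehyde
Product: 13 2,3,4-tris(benzyloxy)-6-methylbenzoic acid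
Conditions: NaClO2, NaH2PO4, 2-methylbut-2-ene (excess), t-BuOH/THF/H2O, rt
Reagents that add atoms: sodium chlorite NaClO2, [Na+].[O-]Cl=O (one oxygen)
Why: Pinnick oxidation converts the hindered aldehyde into the acid under buffered, mild conditions that leave benzyl ethers alone, and the excess alkene traps HOCl before it can chlorinate the electron-rich ring.

Step 6
Reactants: 13 2,3,4-tris(benzyloxy)-6-methylbenzoic acid; 8 methyl 2,4-dihydroxy-3,6-dimethylbenzoate
Product: 15 methyl 2-hydroxy-3,6-dimethyl-4-{[2,3,4-tris(benzyloxy)-6-methylbenzoyl]oxy}benzoate, via mixed anhydride 14 (not isolated)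
Conditions: (CF3CO)2O, toluene, 0 °C → rt
Reagents that add atoms: trifluoroacetic anhydride, O=C(OC(=O)C(F)(F)F)C(F)(F)F (its CF3CO group is found only in 14)
Why: Mixed-anhydride esterification as commonly used for depsides: 13 is turned into the aroyl trifluoroacetate 14, which hands its electron-rich aroyl group to the C4 hydroxyl of 8, because the C2 hydroxyl is tied up in a hydrogen bond to the C1 ester carbonyl and is flanked on both sides.

Step 7
Reactants: 15 methyl 2-hydroxy-3,6-dimethyl-4-{[2,3,4-tris(benzyloxy)-6-methylbenzoyl]oxy}benzoate
Product: 16 methyl 2-hydroxy-3,6-dimethyl-4-[(2,3,4-trihydroxy-6-methylbenzoyl)oxy]benzoate (target)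
Conditions: H2 (1 atm), 10% Pd/C, EtOAc, rt; filtration under argon
Reagents that add atoms: none
Why: Catalytic hydrogenolysis of the three benzyl aryl ethers over Pd/C, to which the aryl ester and the methyl ester are inert; a non-nucleophilic solvent keeps the depside bond safe from alcoholysis, and air is excluded because the freed pyrogallol unit is easily oxidised.

Compound list
1 | dimethyl malonate | COC(=O)CC(=O)OC | starting material
2 | (E)-hex-4-en-3-one | CCC(=O)/C=C/C | starting material
3 | dimethyl 2-(4-oxohexan-2-yl)propanedioate (racemic Michael adduct) | CCC(=O)CC(C)C(C(=O)OC)C(=O)OC | intermediate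
4 | sodium 6-(methoxycarbonyl)-2,5-dimethyl-3-oxocyclohex-1-en-1-olate (mixture of diastereomers) | COC(=O)C1C(C)CC(=O)C(C)=C1[O-].[Na+] | intermediate
5 | methyl 3,6-dimethyl-2,4-dioxocyclohexane-1-carboxylate (mixture of diastereomers and enol forms) | COC(=O)C1C(C)CC(=O)C(C)C1=O | intermediate
6 | methyl 3-bromo-3,6-dimethyl-2,4-dioxocyclohexane-1-carboxylate (mixture of diastereomers) | COC(=O)C1C(C)CC(=O)C(C)(Br)C1=O | intermediate
7 | methyl 5-bromo-3,6-dimethyl-2,4-dioxocyclohexane-1-carboxylate (mixture of diastereomers) | COC(=O)C1C(C)C(Br)C(=O)C(C)C1=O | intermediate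
8 | methyl 2,4-dihydroxy-3,6-dimethylbenzoate | COC(=O)c1c(C)cc(O)c(C)c1O | intermediate
9 | 5-methylbenzene-1,2,3-triol | Cc1cc(O)c(O)c(O)c1 | starting material
10 | 1,2,3-tris(benzyloxy)-5-methylbenzene | Cc1cc(OCc2ccccc2)c(OCc2ccccc2)c(OCc2ccccc2)c1 | intermediate
11 | N-{[2,3,4-tris(benzyloxy)-6-methylphenyl]methylidene}-N-methylmethanaminium chloride | C[N+](C)=Cc1c(C)cc(OCc2ccccc2)c(OCc2ccccc2)c1OCc2ccccc2.[Cl-] | intermediate
12 | 2,3,4-tris(benzyloxy)-6-methylbenzaldehyde | Cc1cc(OCc2ccccc2)c(OCc2ccccc2)c(OCc2ccccc2)c1C=O | intermediate
13 | 2,3,4-tris(benzyloxy)-6-methylbenzoic acid | Cc1cc(OCc2ccccc2)c(OCc2ccccc2)c(OCc2ccccc2)c1C(=O)O | intermediate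
14 | 2,3,4-tris(benzyloxy)-6-methylbenzoic trifluoroacetic anhydride | Cc1cc(OCc2ccccc2)c(OCc2ccccc2)c(OCc2ccccc2)c1C(=O)OC(=O)C(F)(F)F | intermediate
15 | methyl 2-hydroxy-3,6-dimethyl-4-{[2,3,4-tris(benzyloxy)-6-methylbenzoyl]oxy}benzoate | COC(=O)c1c(C)cc(OC(=O)c2c(C)cc(OCc3ccccc3)c(OCc3ccccc3)c2OCc3ccccc3)c(C)c1O | intermediate
16 | methyl 2-hydroxy-3,6-dimethyl-4-[(2,3,4-trihydroxy-6-methylbenzoyl)oxy]benzoate | COC(=O)c1c(C)cc(OC(=O)c2c(C)cc(O)c(O)c2O)c(C)c1O | target

Total step count: 7
Longest linear sequence: 5 steps (3, 4, 5, 6, 7); the ring A branch (1, 2, 6, 7) has 4.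

Steps most likely to fail

Step 2. The bromo diones can pass electrophilic bromine to the very electron-rich resorcylate as it forms. Ring bromination at C5 would then compete with dehydrobromination, and part of the dione would stay unoxidised. The fallback accepts the over-bromination instead of fighting it. It sets out from 5. Excess Br2 in AcOH at rt should carry all material through aromatisation and ring bromination to methyl 5-bromo-2,4-dihydroxy-3,6-dimethylbenzoate F1. Reductive removal of the aryl bromide (H2, 10% Pd/C, NaOAc, MeOH, rt) then comes back to the route at 8.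

Step 6. Acyl transfer between a di-ortho-substituted aroyl group and a phenol flanked by a methyl group may be slow. That leaves time for acid-induced loss of benzyl groups and for trifluoroacetylation of the phenol. The fallback replaces the acidic mixed-anhydride coupling by an anionic acylation and sets out from 13 and 8.
- Acid 13 is converted with (COCl)2 and catalytic DMF in CH2Cl2 into 2,3,4-tris(benzyloxy)-6-methylbenzoyl chloride F2.
- Phenol 8 is deprotonated with NaH (1.0 equiv) in THF at 0 °C at its more acidic, unchelated C4 hydroxyl. This gives sodium 3-hydroxy-4-(methoxycarbonyl)-2,5-dimethylphenolate F3.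
- The two are combined at 0 °C → rt, which comes back to the route at 15.

Step 4. Chloride may attack the benzyl group next to the new iminium carbon under the acidic conditions and remove it, or substitution at the crowded ring position may be sluggish. The fallback installs the carboxyl carbon as an electrophile on an aryl anion and sets out from 10.
- NBS in MeCN at 0 °C in the dark should give 1,2,3-tris(benzyloxy)-4-bromo-5-methylbenzene F4. The symmetry argument again allows only one isomer.
- Bromine–lithium exchange with n-BuLi in THF at −78 °C gives [2,3,4-tris(benzyloxy)-6-methylphenyl]lithium F5.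
- Quenching with CO2 gives lithium 2,3,4-tris(benzyloxy)-6-methylbenzoate F6.
- Acidification with aq. HCl comes back to the route at 13, which also bypasses step 5.

Further compounds
F1 | step 2 | methyl 5-bromo-2,4-dihydroxy-3,6-dimethylbenzoate | COC(=O)c1c(C)c(Br)c(O)c(C)c1O
F2 | step 6 | 2,3,4-tris(benzyloxy)-6-methylbenzoyl chloride | Cc1cc(OCc2ccccc2)c(OCc2ccccc2)c(OCc2ccccc2)c1C(=O)Cl
F3 | step 6 | sodium 3-hydroxy-4-(methoxycarbonyl)-2,5-dimethylphenolate | COC(=O)c1c(C)cc([O-])c(C)c1O.[Na+]
F4 | step 4 | 1,2,3-tris(benzyloxy)-4-bromo-5-methylbenzene | Cc1cc(OCc2ccccc2)c(OCc2ccccc2)c(OCc2ccccc2)c1Br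
F5 | step 4 | [2,3,4-tris(benzyloxy)-6-methylphenyl]lithium | [Li]c1c(C)cc(OCc2ccccc2)c(OCc2ccccc2)c1OCc2ccccc2
F6 | step 4 | lithium 2,3,4-tris(benzyloxy)-6-methylbenzoate | Cc1cc(OCc2ccccc2)c(OCc2ccccc2)c(OCc2ccccc2)c1C(=O)[O-].[Li+]
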